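## Retrosynthetic overview

1. The 2-methoxy-1,4-benzoquinone (C1=O, C2–OMe, C3–H, C4=O, C5–CH3, C6–alkyl) is taken back to a resorcinol mono-silyl ether by oxidation at the free para CH, desilylation and O-methylation. The six-membered ring is the only ring of the target and is made in one step.
2. Key disconnection: ring bonds C2–C3 and C4–C5 lead to a 3-alkyl-2-methylcyclobut-2-enone and (triisopropylsiloxy)ethyne. They are joined by a thermal benzannulation that cleaves the cyclobutenone C(=O)–C(CH3) bond.
3. Enabling feature: the oxygen-bearing ring carbons C2 and C4 are 1,3-related across the only ring CH (C3), a resorcinol pattern, and C1 is para to C4. Hence C3–C4 maps onto an ynol ether, C2 onto a ketene carbonyl carbon, C2–C1–C6=C5 onto the cyclobutenone ring, and C1 can be oxidised last.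
4. The cyclobutenone comes from the chain Grignard reagent and 3-ethoxy-2-methylcyclobut-2-enone (dichloroketene + 1-ethoxypropyne). The chain chloride comes from Zweifel olefination and diimide reduction of a secondary boronic ester with an (E)-8-chlorooctenyl unit.
5. Chain stereocentres: C15′ from (S)-1-bromo-2-methylbutane; C13′, C11′, C9′ by three reagent-controlled lithiation–borylations alternating with Matteson CH2 insertions. Ring order: cyclobutenone (steps 11–13), benzenoid ring (step 15), quinone (step 18).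

Key step: step 15

Remark on availability: ethyl 2,4,6-triisopropylbenzoate, (+)-sparteine, 8-chlorooct-1-yne, 1-ethoxyprop-1-yne and ethynylmagnesium bromide solution are taken as purchasable.

Remark on the carbenoid: stannane 6 is the stored, enantiopure carbenoid precursor. In steps 3, 5 and 7 it is a reactant, and the lithiated benzoate released from it by tin–lithium exchange acts there as a reagent made and used up in the flask.

Abbreviations: R* = (9R,11R,13S,15S)-9,11,13,15-tetramethylheptadecyl (chain numbered from the ring, C1′–C17′); Bpin = 4,4,5,5-tetramethyl-1,3,2-dioxaborolan-2-yl; TIPS = tri(propan-2-yl)silyl.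

## Route

Step 1
Reactants: 1 (S)-1-bromo-2-methylbutane
Product: 3 4,4,5,5-tetramethyl-2-[(2R)-2-methylbutyl]-1,3,2-dioxaborolane, via Grignard reagent 2 (not isolated)
Conditions: Mg, THF, rt → 50 °C; then i-PrOBpin, −78 °C → rt; aq. NH4Cl
Reagents that add atoms: 2-isopropoxy-4,4,5,5-tetramethyl-1,3,2-dioxaborolane, CC(C)OB1OC(C)(C)C(C)(C)O1
Why: Grignard formation and borylation with an alkoxyboronic ester should leave the β-stereocentre untouched, so C15′ comes from the chiral pool; the descriptor becomes R only because CH2B ranks below ethyl.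

Step 2
Reactants: 4 ethyl 2,4,6-triisopropylbenzoate
Product: 6 (R)-1-(trimethylstannyl)ethyl 2,4,6-triisopropylbenzoate, via α-lithio benzoate 5 (not isolated)
Conditions: s-BuLi, (+)-sparteine, Et2O, −78 °C; Me3SnCl, −78 °C → rt; recrystallisation
Reagents that add atoms: chlorotrimethylstannane, C[Sn](C)(C)Cl
Why: Sparteine-mediated enantioselective α-deprotonation ((+)-sparteine removes the pro-R hydrogen) should give the configurationally stable organolithium 5, which is stannylated with retention; recrystallisation is expected to upgrade 6 to a single enantiomer that stores the chirality for steps 3, 5 and 7.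

Step 3
Reactants: 3 4,4,5,5-tetramethyl-2-[(2R)-2-methylbutyl]-1,3,2-dioxaborolane; 6 (R)-1-(trimethylstannyl)ethyl 2,4,6-triisopropylbenzoate
Product: 8 4,4,5,5-tetramethyl-2-[(2S,4S)-4-methylhexan-2-yl]-1,3,2-dioxaborolane, via boronate complex 7 (not isolated)
Conditions: 6, n-BuLi, Et2O, −78 °C (Sn–Li exchange); then 3, −78 °C → rt, then 35 °C; aq. NH4Cl
Reagents that add atoms: none
Why: Lithiation–borylation: tin–lithium exchange on stannane 6 releases, with retention, the same (R)-configured α-lithiated benzoate that was stannylated in step 2, now as the carbenoid reagent; boron traps it with retention to give 7, and the anti-periplanar 1,2-metallate shift (inversion at the carbenoid carbon, loss of the benzoate) should set C13′ under reagent control, syn to C15′.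

Step 4
Reactants: 8 4,4,5,5-tetramethyl-2-[(2S,4S)-4-methylhexan-2-yl]-1,3,2-dioxaborolane
Product: 10 2-[(2R,4S)-2,4-dimethylhexyl]-4,4,5,5-tetramethyl-1,3,2-dioxaborolane, via chloromethyl boronate 9 (not isolated)
Conditions: BrCH2Cl, n-BuLi, THF, −78 °C → rt
Reagents that add atoms: bromochloromethane, ClCBr
Why: Matteson homologation: chloromethyllithium formed in situ adds to boron and the 1,2-shift of the secondary alkyl group, with retention at the migrating carbon, should insert the C12′ methylene.

Step 5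
Reactants: 10 2-[(2R,4S)-2,4-dimethylhexyl]-4,4,5,5-tetramethyl-1,3,2-dioxaborolane; 6 (R)-1-(trimethylstannyl)ethyl 2,4,6-triisopropylbenzoate
Product: 12 2-[(2S,4R,6S)-4,6-dimethyloctan-2-yl]-4,4,5,5-tetramethyl-1,3,2-dioxaborolane, via boronate complex 11 (not isolated)
Conditions: 6, n-BuLi, Et2O, −78 °C (Sn–Li exchange); then 10, −78 °C → rt, then 35 °C; aq. NH4Cl
Reagents that add atoms: none
Why: Second lithiation–borylation: the carbenoid reagent released from 6 by tin–lithium exchange is trapped by boron with retention to give 11, and the 1,2-metallate shift with inversion should set C11′ syn to C13′ under reagent control, irrespective of the existing centres.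

Step 6
Reactants: 12 2-[(2S,4R,6S)-4,6-dimethyloctan-2-yl]-4,4,5,5-tetramethyl-1,3,2-dioxaborolane
Product: 14 4,4,5,5-tetramethyl-2-[(2R,4R,6S)-2,4,6-trimethyloctyl]-1,3,2-dioxaborolane, via chloromethyl boronate 13 (not isolated)
Conditions: BrCH2Cl, n-BuLi, THF, −78 °C → rt
Reagents that add atoms: bromochloromethane, ClCBr
Why: Matteson homologation with retention at the migrating stereocentre should insert the C10′ methylene.

Step 7
Reactants: 14 4,4,5,5-tetramethyl-2-[(2R,4R,6S)-2,4,6-trimethyloctyl]-1,3,2-dioxaborolane; 6 (R)-1-(trimethylstannyl)ethyl 2,4,6-triisopropylbenzoate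
Product: 16 4,4,5,5-tetramethyl-2-[(2S,4R,6S,8S)-4,6,8-trimethyldecan-2-yl]-1,3,2-dioxaborolane, via boronate complex 15 (not isolated)
Conditions: 6, n-BuLi, Et2O, −78 °C (Sn–Li exchange); then 14, −78 °C → rt, then 35 °C; aq. NH4Cl
Reagents that add atoms: none
Why: Third lithiation–borylation: the carbenoid reagent released from 6 is trapped by boron with retention to give 15, and the stereospecific 1,2-metallate rearrangement should set C9′, completing the all-syn tetramethyl array.

Step 8
Reactants: 17 8-chlorooct-1-yne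
Product: 19 (E)-8-chloro-1-iodooct-1-ene, via alkenylzirconocene 18 (not isolated)
Conditions: Cp2Zr(H)Cl, THF, rt; then I2, 0 °C
Reagents that add atoms: iodine, II
Why: Hydrozirconation with the Schwartz reagent is a syn addition placing zirconium at the terminal carbon, and iodinolysis with retention should give the (E)-alkenyl iodide; the primary chloride is inert.

Step 9
Reactants: 19 (E)-8-chloro-1-iodooct-1-ene; 16 4,4,5,5-tetramethyl-2-[(2S,4R,6S,8S)-4,6,8-trimethyldecan-2-yl]-1,3,2-dioxaborolane
Product: 23 (7Z,9S,11S,13S,15S)-1-chloro-9,11,13,15-tetramethylheptadec-7-ene, via alkenyllithium 20 (not isolated), via alkenyl boronate 21 (not isolated), via β-iodo boronic ester 22 (not isolated)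
Conditions: 19, t-BuLi (2 equiv), Et2O, −78 °C; 16, THF, −78 → 0 °C; I2, THF, −78 °C; NaOMe, MeOH, −78 °C → rt
Reagents that add atoms: none
Why: Zweifel olefination: the alkenyllithium adds to boron, iodination triggers 1,2-migration of the secondary alkyl group with retention at C9′, and methoxide-induced anti elimination should give the (Z)-alkene; the alkyl chloride does not react at −78 °C.

Step 10
Reactants: 23 (7Z,9S,11S,13S,15S)-1-chloro-9,11,13,15-tetramethylheptadec-7-ene
Product: 24 (9R,11R,13S,15S)-1-chloro-9,11,13,15-tetramethylheptadecane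
Conditions: TsNHNH2, NaOAc, DME/H2O, reflux
Reagents that add atoms: none
Why: Diimide reduction (concerted syn transfer of H2) should saturate the cis-alkene without a metal hydride that could move the double bond into the allylic C9′ stereocentre, and it leaves the C–Cl bond intact.

Step 11
Reactants: 25 1-ethoxyprop-1-yne; 26 dichloroacetyl chloride
Product: 28 4,4-dichloro-3-ethoxy-2-methylcyclobut-2-en-1-one, via dichloroketene 27 (not isolated)
Conditions: Et3N, slow addition of 26, Et2O/hexane, 0 °C → rt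
Reagents that add atoms: none
Why: Ketene–alkyne [2+2] cycloaddition: the nucleophilic methyl-bearing carbon of the ynol ether attacks the carbonyl carbon of dichloroketene, so methyl should end up at C2 and ethoxy at C3.

Step 12
Reactants: 28 4,4-dichloro-3-ethoxy-2-methylcyclobut-2-en-1-one
Product: 29 3-ethoxy-2-methylcyclobut-2-en-1-one
Conditions: Zn dust, AcOH, TMEDA, EtOH, 0 °C → rt
Reagents that add atoms: none
Why: Reductive dechlorination of the α,α-dichloroketone by zinc (zinc enolates protonated by acetic acid) is the standard follow-up to dichloroketene cycloadditions and should spare the vinylogous ester.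

Step 13
Reactants: 24 (9R,11R,13S,15S)-1-chloro-9,11,13,15-tetramethylheptadecane; 29 3-ethoxy-2-methylcyclobut-2-en-1-one
Product: 32 2-methyl-3-[(9R,11R,13S,15S)-9,11,13,15-tetramethylheptadecyl]cyclobut-2-en-1-one, via Grignard reagent 30 (not isolated), via cyclobutenol magnesium alkoxide 31 (not isolated)
Conditions: 24, Mg (BrCH2CH2Br activation), THF, reflux; 29, THF, −78 → 0 °C; 1 M HCl, 0 °C → rt
Reagents that add atoms: water, O
Why: 1,2-Addition of the Grignard reagent to the vinylogous ester carbonyl followed by acid hydrolysis and dehydration (Stork–Danheiser-type 1,3-carbonyl transposition) should give the 3-alkyl-2-methylcyclobutenone; no chain stereocentre is near the reacting sites.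

Step 14
Reactants: 33 ethynylmagnesium bromide
Product: 35 (ethynyloxy)tri(propan-2-yl)silane, via magnesium ynolate 34 (not isolated)
Conditions: t-BuOOH, LiHMDS, THF, −78 °C; then 33, −78 → 0 °C; TIPSOTf, −78 → 0 °C
Reagents that add atoms: tert-butyl hydroperoxide, CC(C)(C)OO; triisopropylsilyl trifluoromethanesulfonate, CC(C)[Si](OS(=O)(=O)C(F)(F)F)(C(C)C)C(C)C
Why: Electrophilic oxygenation of the metal acetylide by lithium tert-butyl peroxide should give the ynolate, which the bulky, hard silyl triflate is expected to silylate at oxygen rather than carbon.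

Step 15
Reactants: 32 2-methyl-3-[(9R,11R,13S,15S)-9,11,13,15-tetramethylheptadecyl]cyclobut-2-en-1-one; 35 (ethynyloxy)tri(propan-2-yl)silane
Product: 40 4-methyl-5-[(9R,11R,13S,15S)-9,11,13,15-tetramethylheptadecyl]-3-{[tri(propan-2-yl)silyl]oxy}phenol, via vinylketene 36 (not isolated), via 4-alkenylcyclobutenone 37 (not isolated), via dienylketene 38 (not isolated), via cyclohexadienone 39 (not isolated)
Conditions: 35 (2 equiv), toluene, 80 → 110 °C, sealed tube, Ar
Reagents that add atoms: none
Why: Heating opens cyclobutenone 32 by 4π-electrocyclic cleavage of its C1–C4 bond to vinylketene 36, which undergoes a polarity-controlled [2+2] cycloaddition with the siloxyalkyne (≡CH carbon to the ketene carbonyl carbon, siloxy carbon to the methyl-bearing carbon) to give 37; a second 4π opening cleaves the old C1–C2 bond to give dienylketene 38, which closes by 6π-electrocyclisation between the ketene carbon and the terminal CH2 to 39, and this tautomerises to phenol 40. The closest known reaction type is the Danheiser benzannulation of cyclobutenones with alkoxy- and siloxyacetylenes, which gives resorcinol monoethers of this substitution pattern. The transient four-membered ring of 37 closes by ketene–alkyne [2+2] cycloaddition and the benzenoid ring by thermal disrotatory 6π-electrocyclisation; net, only the bonds CH–C(OH) and C(OSi)–C(CH3) are new and the cyclobutenone C(=O)–C(CH3) bond is lost. No lasting stereocentre is created (the quaternary carbon of 37 and the sp3 CH2 of 39 are erased by ring opening and aromatisation), and the four remote methyl stereocentres should be untouched under neutral thermal conditions. The step needs regiocontrol in the [2+2] event, secured by the matched polarity of the electrophilic ketene carbon and the β-nucleophilic ynol ether, and a cis-dienylketene, secured because ring opening of 37 is reversible and only the isomer with the alkenyl group cis to the ketene is drained by cyclisation; excess 35 should suppress ketene dimerisation and acylation of 40.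

Step 16
Reactants: 40 4-methyl-5-[(9R,11R,13S,15S)-9,11,13,15-tetramethylheptadecyl]-3-{[tri(propan-2-yl)silyl]oxy}phenol
Product: 41 {5-methoxy-2-methyl-3-[(9R,11R,13S,15S)-9,11,13,15-tetramethylheptadecyl]phenoxy}tri(propan-2-yl)silane
Conditions: MeI, K2CO3, acetone, rt → 40 °C
Reagents that add atoms: iodomethane, CI
Why: Williamson O-methylation of the only free phenol installs the methoxy group of the target; the hindered aryl TIPS ether should survive carbonate in acetone.

Step 17
Reactants: 41 {5-methoxy-2-methyl-3-[(9R,11R,13S,15S)-9,11,13,15-tetramethylheptadecyl]phenoxy}tri(propan-2-yl)silane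
Product: 42 5-methoxy-2-methyl-3-[(9R,11R,13S,15S)-9,11,13,15-tetramethylheptadecyl]phenol
Conditions: TBAF, THF, 0 °C; aq. NH4Cl
Reagents that add atoms: none
Why: Fluoride-induced cleavage of the aryl silyl ether should unmask the phenol whose oxygen becomes the C4 carbonyl, leaving the methyl ether untouched.

Step 18
Reactants: 42 5-methoxy-2-methyl-3-[(9R,11R,13S,15S)-9,11,13,15-tetramethylheptadecyl]phenol
Product: 43 2-methoxy-5-methyl-6-[(9R,11R,13S,15S)-9,11,13,15-tetramethylheptadecyl]cyclohexa-2,5-diene-1,4-dione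
Conditions: Fremy's salt (2.5 equiv), KH2PO4 buffer, acetone/H2O, Aliquat 336, rt
Reagents that add atoms: potassium nitrosodisulfonate, [O]N(S(=O)(=O)[O-])S(=O)(=O)[O-].[K+].[K+]
Why: Teuber oxidation: Fremy's radical forms the phenoxyl radical, a second equivalent is captured at the unsubstituted carbon para to the hydroxyl, and loss of imidodisulfonate should give the p-quinone regiospecifically.

## Compound list

1 | (S)-1-bromo-2-methylbutane | CC[C@H](C)CBr | starting material
2 | (S)-2-methylbutylmagnesium bromide | CC[C@H](C)C[Mg]Br | intermediate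
3 | 4,4,5,5-tetramethyl-2-[(2R)-2-methylbutyl]-1,3,2-dioxaborolane | CC[C@H](C)CB1OC(C)(C)C(C)(C)O1 | intermediate
4 | ethyl 2,4,6-triisopropylbenzoate | CCOC(=O)c1c(C(C)C)cc(C(C)C)cc1C(C)C | starting material
5 | (R)-1-lithioethyl 2,4,6-triisopropylbenzoate | C[C@@H]([Li])OC(=O)c1c(C(C)C)cc(C(C)C)cc1C(C)C | intermediate
6 | (R)-1-(trimethylstannyl)ethyl 2,4,6-triisopropylbenzoate | C[C@@H]([Sn](C)(C)C)OC(=O)c1c(C(C)C)cc(C(C)C)cc1C(C)C | intermediate
7 | lithium boronate complex of 3 and the lithiated benzoate from 6 (boron in place of lithium, configuration retained) | CC[C@H](C)C[B-]1(OC(C)(C)C(C)(C)O1)[C@H](C)OC(=O)c1c(C(C)C)cc(C(C)C)cc1C(C)C.[Li+] | intermediate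
8 | 4,4,5,5-tetramethyl-2-[(2S,4S)-4-methylhexan-2-yl]-1,3,2-dioxaborolane | CC[C@H](C)C[C@H](C)B1OC(C)(C)C(C)(C)O1 | intermediate
9 | lithium (chloromethyl)boronate complex of 8 | CC[C@H](C)C[C@H](C)[B-]1(CCl)OC(C)(C)C(C)(C)O1.[Li+] | intermediate
10 | 2-[(2R,4S)-2,4-dimethylhexyl]-4,4,5,5-tetramethyl-1,3,2-dioxaborolane | CC[C@H](C)C[C@H](C)CB1OC(C)(C)C(C)(C)O1 | intermediate
11 | lithium boronate complex of 10 and the lithiated benzoate from 6 | CC[C@H](C)C[C@H](C)C[B-]1(OC(C)(C)C(C)(C)O1)[C@H](C)OC(=O)c1c(C(C)C)cc(C(C)C)cc1C(C)C.[Li+] | intermediate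
12 | 2-[(2S,4R,6S)-4,6-dimethyloctan-2-yl]-4,4,5,5-tetramethyl-1,3,2-dioxaborolane | CC[C@H](C)C[C@H](C)C[C@H](C)B1OC(C)(C)C(C)(C)O1 | intermediate
13 | lithium (chloromethyl)boronate complex of 12 | CC[C@H](C)C[C@H](C)C[C@H](C)[B-]1(CCl)OC(C)(C)C(C)(C)O1.[Li+] | intermediate
14 | 4,4,5,5-tetramethyl-2-[(2R,4R,6S)-2,4,6-trimethyloctyl]-1,3,2-dioxaborolane | CC[C@H](C)C[C@H](C)C[C@H](C)CB1OC(C)(C)C(C)(C)O1 | intermediate
15 | lithium boronate complex of 14 and the lithiated benzoate from 6 | CC[C@H](C)C[C@H](C)C[C@H](C)C[B-]1(OC(C)(C)C(C)(C)O1)[C@H](C)OC(=O)c1c(C(C)C)cc(C(C)C)cc1C(C)C.[Li+] | intermediate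
16 | 4,4,5,5-tetramethyl-2-[(2S,4R,6S,8S)-4,6,8-trimethyldecan-2-yl]-1,3,2-dioxaborolane | CC[C@H](C)C[C@H](C)C[C@H](C)C[C@H](C)B1OC(C)(C)C(C)(C)O1 | intermediate
17 | 8-chlorooct-1-yne | C#CCCCCCCCl | starting material
18 | (E)-(8-chlorooct-1-enyl)zirconocene chloride | ClCCCCCC/C=C/[Zr](Cl)(C1C=CC=C1)C1C=CC=C1 | intermediate
19 | (E)-8-chloro-1-iodooct-1-ene | ClCCCCCC/C=C/I | intermediate
20 | (E)-8-chlorooct-1-enyllithium | ClCCCCCC/C=C/[Li] | intermediate
21 | lithium (E)-alkenyl boronate complex of 16 with 20 | CC[C@H](C)C[C@H](C)C[C@H](C)C[C@H](C)[B-]1(/C=C/CCCCCCCl)OC(C)(C)C(C)(C)O1.[Li+] | intermediate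
22 | β-iodo boronic ester: 2-[(9S,11S,13S,15S)-1-chloro-7-iodo-9,11,13,15-tetramethylheptadecan-8-yl]-Bpin (C7, C8 transient) | CC[C@H](C)C[C@H](C)C[C@H](C)C[C@H](C)C(B1OC(C)(C)C(C)(C)O1)C(I)CCCCCCCl | intermediate
23 | (7Z,9S,11S,13S,15S)-1-chloro-9,11,13,15-tetramethylheptadec-7-ene | CC[C@H](C)C[C@H](C)C[C@H](C)C[C@H](C)/C=C\CCCCCCCl | intermediate
24 | (9R,11R,13S,15S)-1-chloro-9,11,13,15-tetramethylheptadecane | CC[C@H](C)C[C@H](C)C[C@H](C)C[C@H](C)CCCCCCCCCl | intermediate
25 | 1-ethoxyprop-1-yne | CC#COCC | starting material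
26 | dichloroacetyl chloride | ClC(Cl)C(Cl)=O | starting material
27 | dichloroketene | ClC(Cl)=C=O | intermediate
28 | 4,4-dichloro-3-ethoxy-2-methylcyclobut-2-en-1-one | CCOC1=C(C)C(=O)C1(Cl)Cl | intermediate
29 | 3-ethoxy-2-methylcyclobut-2-en-1-one | CCOC1=C(C)C(=O)C1 | intermediate
30 | R*-magnesium chloride | CC[C@H](C)C[C@H](C)C[C@H](C)C[C@H](C)CCCCCCCC[Mg]Cl | intermediate
31 | chloromagnesium 3-ethoxy-2-methyl-1-R*-cyclobut-2-en-1-olate (C1 unspecified) | CC[C@H](C)C[C@H](C)C[C@H](C)C[C@H](C)CCCCCCCCC1(O[Mg]Cl)CC(OCC)=C1C | intermediate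
32 | 2-methyl-3-R*-cyclobut-2-en-1-one | CC[C@H](C)C[C@H](C)C[C@H](C)C[C@H](C)CCCCCCCCC1=C(C)C(=O)C1 | intermediate
33 | ethynylmagnesium bromide | C#C[Mg]Br | starting material
34 | bromomagnesium ethynolate | C#CO[Mg]Br | intermediate
35 | (ethynyloxy)tri(propan-2-yl)silane | C#CO[Si](C(C)C)(C(C)C)C(C)C | intermediate
36 | vinylketene: 2-methyl-3-R*-buta-1,3-dien-1-one | CC[C@H](C)C[C@H](C)C[C@H](C)C[C@H](C)CCCCCCCCC(=C)C(C)=C=O | intermediate
37 | 4-methyl-4-(1-R*-ethenyl)-3-(TIPS-oxy)cyclobut-2-en-1-one (C4 transient) | CC[C@H](C)C[C@H](C)C[C@H](C)C[C@H](C)CCCCCCCCC(=C)C1(C)C(=O)C=C1O[Si](C(C)C)(C(C)C)C(C)C | intermediate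
38 | dienylketene: 4-methyl-5-R*-3-(TIPS-oxy)hexa-1,3,5-trien-1-one, ketene cis to the alkenyl group | CC[C@H](C)C[C@H](C)C[C@H](C)C[C@H](C)CCCCCCCCC(=C)/C(C)=C(\C=C=O)O[Si](C(C)C)(C(C)C)C(C)C | intermediate
39 | 4-methyl-5-R*-3-(TIPS-oxy)cyclohexa-2,4-dien-1-one | CC[C@H](C)C[C@H](C)C[C@H](C)C[C@H](C)CCCCCCCCC1=C(C)C(O[Si](C(C)C)(C(C)C)C(C)C)=CC(=O)C1 | intermediate
40 | 4-methyl-5-R*-3-(TIPS-oxy)phenol | CC[C@H](C)C[C@H](C)C[C@H](C)C[C@H](C)CCCCCCCCc1cc(O)cc(O[Si](C(C)C)(C(C)C)C(C)C)c1C | intermediate
41 | (5-methoxy-2-methyl-3-R*-phenoxy)tri(propan-2-yl)silane | CC[C@H](C)C[C@H](C)C[C@H](C)C[C@H](C)CCCCCCCCc1cc(OC)cc(O[Si](C(C)C)(C(C)C)C(C)C)c1C | intermediate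
42 | 5-methoxy-2-methyl-3-R*-phenol | CC[C@H](C)C[C@H](C)C[C@H](C)C[C@H](C)CCCCCCCCc1cc(OC)cc(O)c1C | intermediate
43 | 2-methoxy-5-methyl-6-[(9R,11R,13S,15S)-9,11,13,15-tetramethylheptadecyl]cyclohexa-2,5-diene-1,4-dione | CC[C@H](C)C[C@H](C)C[C@H](C)C[C@H](C)CCCCCCCCC1=C(C)C(=O)C=C(OC)C1=O | target

## Step count and risks

Total: 18 steps. Longest linear sequence: 13 steps (1, 3, 4, 5, 6, 7, 9, 10, 13, 15, 16, 17, 18).

Steps most likely to fail:

Step 14. The parent ynolate may be silylated on carbon or oligomerise, and the volatile siloxyalkyne may be lost on isolation. The fallback sets out from cyclobutenone 32 and uses commercial ethoxyethyne in the same thermal benzannulation (toluene, 80 °C), which should give 3-ethoxy-4-methyl-5-R*-phenol F1. O-Methylation (MeI, K2CO3) would give 1-ethoxy-5-methoxy-2-methyl-3-R*-benzene F2. NBS in MeCN is expected to brominate the position para to the ethoxy group, between the methoxy group and the chain, to give 2-bromo-5-ethoxy-1-methoxy-4-methyl-3-R*-benzene F3. Palladium-catalysed hydroxylation (KOH, Pd2(dba)3, t-BuXPhos, dioxane/H2O) would give 4-ethoxy-2-methoxy-5-methyl-6-R*-phenol F4. Oxidative de-ethylation of this p-alkoxyphenol with ceric ammonium nitrate comes back to the route at target 43.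

Step 15. The vinylketene may dimerise or acylate the product phenol faster than it is captured by the alkyne, or the 4-alkenylcyclobutenone may not open fully. The fallback abandons ring construction and sets out from chloride 24 through its Grignard reagent 30. Kumada coupling with 1-bromo-3,5-dimethoxybenzene (PdCl2(dppf), THF) would give 1,3-dimethoxy-5-R*-benzene F5. NBS would give 2-bromo-1,5-dimethoxy-3-R*-benzene F6. Palladium-catalysed methylation with trimethylboroxine (K2CO3) would give 1,5-dimethoxy-2-methyl-3-R*-benzene F7. A second NBS bromination at the remaining position between methoxy and chain would give 2-bromo-1,5-dimethoxy-4-methyl-3-R*-benzene F8. Palladium-catalysed hydroxylation (KOH) would give 2,4-dimethoxy-5-methyl-6-R*-phenol F9. Ceric ammonium nitrate oxidation, with loss of the para methyl ether, comes back to the route at target 43.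

Step 9. Boronate formation at the hindered secondary boronic ester may be incomplete, or the iodination–elimination may not be stereospecific, giving mixtures that are hard to purify. The fallback sets out from boronic ester 16. A further Matteson homologation would give 4,4,5,5-tetramethyl-2-[(2R,4R,6S,8S)-2,4,6,8-tetramethyldecyl]-1,3,2-dioxaborolane F10. Oxidation (NaBO3, THF/H2O) would give (2S,4S,6S,8S)-2,4,6,8-tetramethyldecan-1-ol F11. Tosylation would give (2S,4S,6S,8S)-2,4,6,8-tetramethyldecyl 4-methylbenzenesulfonate F12. Copper-catalysed sp3–sp3 coupling (Li2CuCl4, THF) with 7-chloroheptylmagnesium bromide F13, made from 1-bromo-7-chloroheptane and magnesium, comes back to the route at chloride 24 and also makes steps 8 and 10 unnecessary.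

## Further compounds

F1 | step 14 | 3-ethoxy-4-methyl-5-[(9R,11R,13S,15S)-9,11,13,15-tetramethylheptadecyl]phenol | CC[C@H](C)C[C@H](C)C[C@H](C)C[C@H](C)CCCCCCCCc1cc(O)cc(OCC)c1C
F2 | step 14 | 1-ethoxy-5-methoxy-2-methyl-3-[(9R,11R,13S,15S)-9,11,13,15-tetramethylheptadecyl]benzene | CC[C@H](C)C[C@H](C)C[C@H](C)C[C@H](C)CCCCCCCCc1cc(OC)cc(OCC)c1C
F3 | step 14 | 2-bromo-5-ethoxy-1-methoxy-4-methyl-3-[(9R,11R,13S,15S)-9,11,13,15-tetramethylheptadecyl]benzene | CC[C@H](C)C[C@H](C)C[C@H](C)C[C@H](C)CCCCCCCCc1c(Br)c(OC)cc(OCC)c1C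
F4 | step 14 | 4-ethoxy-2-methoxy-5-methyl-6-[(9R,11R,13S,15S)-9,11,13,15-tetramethylheptadecyl]phenol | CC[C@H](C)C[C@H](C)C[C@H](C)C[C@H](C)CCCCCCCCc1c(O)c(OC)cc(OCC)c1C
F5 | step 15 | 1,3-dimethoxy-5-[(9R,11R,13S,15S)-9,11,13,15-tetramethylheptadecyl]benzene | CC[C@H](C)C[C@H](C)C[C@H](C)C[C@H](C)CCCCCCCCc1cc(OC)cc(OC)c1
F6 | step 15 | 2-bromo-1,5-dimethoxy-3-[(9R,11R,13S,15S)-9,11,13,15-tetramethylheptadecyl]benzene | CC[C@H](C)C[C@H](C)C[C@H](C)C[C@H](C)CCCCCCCCc1cc(OC)cc(OC)c1Br
F7 | step 15 | 1,5-dimethoxy-2-methyl-3-[(9R,11R,13S,15S)-9,11,13,15-tetramethylheptadecyl]benzene | CC[C@H](C)C[C@H](C)C[C@H](C)C[C@H](C)CCCCCCCCc1cc(OC)cc(OC)c1C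
F8 | step 15 | 2-bromo-1,5-dimethoxy-4-methyl-3-[(9R,11R,13S,15S)-9,11,13,15-tetramethylheptadecyl]benzene | CC[C@H](C)C[C@H](C)C[C@H](C)C[C@H](C)CCCCCCCCc1c(Br)c(OC)cc(OC)c1C
F9 | step 15 | 2,4-dimethoxy-5-methyl-6-[(9R,11R,13S,15S)-9,11,13,15-tetramethylheptadecyl]phenol | CC[C@H](C)C[C@H](C)C[C@H](C)C[C@H](C)CCCCCCCCc1c(O)c(OC)cc(OC)c1C
F10 | step 9 | 4,4,5,5-tetramethyl-2-[(2R,4R,6S,8S)-2,4,6,8-tetramethyldecyl]-1,3,2-dioxaborolane | CC[C@H](C)C[C@H](C)C[C@H](C)C[C@H](C)CB1OC(C)(C)C(C)(C)O1
F11 | step 9 | (2S,4S,6S,8S)-2,4,6,8-tetramethyldecan-1-ol | CC[C@H](C)C[C@H](C)C[C@H](C)C[C@H](C)CO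
F12 | step 9 | (2S,4S,6S,8S)-2,4,6,8-tetramethyldecyl 4-methylbenzenesulfonate | CC[C@H](C)C[C@H](C)C[C@H](C)C[C@H](C)COS(=O)(=O)c1ccc(C)cc1
F13 | step 9 | 7-chloroheptylmagnesium bromide | ClCCCCCCC[Mg]Br
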